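# Proposed total synthesis of CNP0261501.1 by a Danheiser benzannulation that writes ring A with a single free phenol

## Analysis of the target

The target (37) is a 2,3-dihydro-1-benzofuran (O1, C2, C3, C3a, C4 to C7, C7a; pyranone atoms primed) whose benzene ring A carries six substituents. These are hydroxyls on C4 and C6, the furan oxygen on C7a, a (2S)-2-methylbutanoyl group on C7, the C3 methylene on C3a and, on C5, a methylene bridge to C3′ of a 6′-ethyl-4′-hydroxy-5′-methylpyran-2′-one. There are two stereocentres, C2 (S, bearing the isopropenyl group) and the α-carbon of the acyl chain (S). They lie five bonds apart across ring A, so neither can direct the other and each needs its own source. The sensitive groups are the isopropenyl alkene (acid, hydrogenation), the allylic aryl ether O1–C2 (ionisation by Lewis acids or zerovalent palladium), the α-stereocentre once it stands beside a ketone (enolisation), the electron-rich ring (oxidation) and the methylene bridge (exchange of its two aryl partners). The difficulty is not the carbon count but ring A: a fully substituted trioxygenated benzene in which three chemically similar oxygens must be told apart. Only the C7a oxygen, flanked by the acyl carbon C7 and the side-chain carbon C3a, may enter the furan; closure through the C4 oxygen would give the regioisomeric benzofuran. The strategy rests on that feature: ring A is not functionalised but built, in a way that delivers the C7a oxygen as the only free hydroxyl.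

## Retrosynthetic reasoning

**Methylene bridge (C5–CH2 and CH2–C3′).** Both bonds to the bridging carbon are cut last, giving the acylated dihydroxybenzofuran 29, the pyranone 34 and a one-carbon iminium electrophile. C5 is the only free position of 29 and lies between two hydroxyls, and C3′ is the nucleophilic carbon of 34. The forward reaction has to favour the crossed product over symmetric dimers, which is arranged by aminomethylating 34 first (35) and releasing the methylidene dione 36 in the presence of 29. Cutting here keeps the acidic pyranone out of every earlier step and lets it be made separately in two steps (34 from 33, from 30 and 31).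

**Oxidation level and protecting groups on ring A (29 back to 26).** The benzyl ether of 28 is removed last among the protecting groups, after the ketone is in place, because the ketone deactivates the ring toward ionisation. The ketone of 28 comes from the benzylic carbinol 27, and 27 from the bis-silyl ether 26. Carrying the acyl carbon as a protected carbinol means that the α-stereocentre is not enolisable during the strongly basic, thermal and redox-condensation steps; the forward sequence has to unmask and oxidise it without losing water from the o-hydroxybenzylic alcohol.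

**O1–C2 (furan ring).** The dihydrofuran of 26 is opened at O1–C2 to the phenol–allylic alcohol 25. This bond is chosen because its formation by intramolecular Mitsunobu displacement is stereospecific: the (R) carbinol becomes (S)-C2 by inversion, so the stereocentre can be set earlier, by reagent control, on a small acyclic ketone. The disconnection requires that only the C7a oxygen is free, which is exactly what 25 and its precursor 24 offer (C4 as benzyl ether, C6 as silyl ether).

**Ring A (C7–C7a, C5–C6, C3a–C7a).** Phenol 24 is cut into cyclobutenone 13 and siloxyalkyne 19. The four-carbon unit C3a–C4–C5 plus the carbonyl carbon (future C7a) comes from 13, and C6–C7 from 19. This cut is made here and not elsewhere because it produces the C7a hydroxyl from the cyclobutenone carbonyl, the C4 oxygen from the benzyloxy group of 13 and the C6 oxygen from the silyloxy group of 19. The three oxygens are therefore differentiated by construction, and both side arms arrive with their stereocentres in place. The forward reaction must be regioselective in the ketene–alkyne cycloaddition.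

**Cyclobutenone 13.** The four-membered ring is cut into the alkylketene 12 (from acid 6 via acid chloride 11) and benzyloxyacetylene 10 (from benzyl alcohol 7 via 8 and 9). Acid 6 is traced through ester 5 to the allylic alcohol 4, whose stereocentre comes from oxazaborolidine-catalysed reduction of enone 3, made from 1 and 2. The C4 centre of 13 needs no control because it becomes aromatic.

**Siloxyalkyne 19.** The C–O alkyne is traced through ynolate 18 to the α-silyloxy ester 17 by Kowalski homologation, and 17 through 16 and 15 to L-isoleucine 14. The amino acid supplies the (S) sec-butyl centre unchanged and, by diazotisation with retention, an oxygen at the carbon that will become the ketone.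

## Alternatives that were turned down

**Alternative 1: isoprene Heck–Tsuji–Trost annulation onto a bromophenol.** The disconnection cuts C3–C3a and O1–C2 at once. In the forward key step the ortho-bromophenol A2 and isoprene A3 would react under a zerovalent palladium catalyst with a chiral phosphine: oxidative addition, Heck insertion into the monosubstituted alkene (C3–C3a), then attack of the phenoxide on the π-allyl complex (O1–C2), giving the bis-MOM ether A1.
- For it: it is the shortest route to the dihydrofuran, it is convergent, it sets C2 catalytically in the ring-forming step, and the acyl group enters intact from the chiral acid. On step economy it is stronger than the chosen route.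
- Against it: A2 needs a regioselective bromination of a ring with two open positions. The aryl bromide is electron-rich and doubly ortho-substituted, so oxidative addition is slow. Insertion at the other alkene of A3 gives the 2-methyl-2-vinyl isomer. Enantiocontrol rests on a ligand acting on a π-allyl complex that equilibrates through its unsubstituted terminus, on a far more hindered phenol than the usual substrates. The enolisable α-stereocentre is exposed to base and heat. The MOM groups must finally be removed with acid beside the isopropenyl group.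
- Comparison: the chosen route is longer, but it secures the oxygen pattern by construction and sets C2 by a stereospecific SN2 closure from a carbinol made under reagent control, with the ketone absent until late.

**Alternative 2: aryne insertion into the carboxylate.** The disconnection cuts the C7a–O and C7–acyl bonds. In the forward key step a fluoride source would generate the C7–C7a aryne from the silyl triflate A5. The caesium carboxylate A6 would add through oxygen at C7a, the position remote from the C6 alkoxy group, and the aryl anion at C7 would take the acyl carbon, giving the o-hydroxyaryl ketone A4.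
- For it: the C7a hydroxyl emerges as the only free one, as in the chosen route. The acyl group arrives at the ketone level, so there is no carbinol detour and no quinone methide risk; on that point it is stronger. The regiochemistry of addition is supported by the inductive effect of the C6 oxygen.
- Against it: no ring is formed, so the furan still has to be closed afterwards. A5 is a pentasubstituted arene that must itself be assembled with all oxygens already differentiated, which only moves the central problem to an earlier stage. Oxygen attack has to occur next to the bulky C3a side chain. The α-stereocentre of A6 and of the product sits next to a carbonyl under basic fluoride at elevated temperature.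
- Comparison: the chosen route builds the differentiated ring in one step from two simple chiral fragments instead of functionalising a preformed arene stepwise.

**Alternative 3: pyranone ring closed last at carbon on the bridge.** The disconnection cuts C4′–C5′ and O1′–C2′. In the forward key step the arylmethylmalonyl dichloride A8 would acylate the enol silane A9 at carbon, and the enol oxygen would close onto the second acyl chloride, giving the bis-silyl ether A7 of the target.
- For it: the bridge carbon is already attached to C5, so no symmetric dimer can form. On the selectivity of bridging it is stronger than the chosen final step.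
- Against it: it does nothing for ring A, so the whole benzofuran core must be made anyway and then extended by a malonate at C5. A bis-acid chloride has to be generated on a molecule with an isopropenyl group, silyl ethers and an enolisable ketone. The annulation liberates HCl at elevated temperature and competes with O-acylation. The pyranone is built in several late steps on the most valuable material.
- Comparison: the chosen route makes the pyranone in two steps from cheap materials and attaches it in one known operation.

Key step: step 11

## Route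

Remark on the chemistry: the ring sp3 carbon of 13, 21 and 23 that becomes aromatic C3a is carried as an epimer mixture, and the silyl-protected carbinol carbon of the acyl arm (S as drawn, from 14) is a spectator that is oxidised in step 15.

Step 1
Reactants: 1 methyl 4-chloro-4-oxobutanoate; 2 isopropenylmagnesium bromide
Product: 3 methyl 5-methyl-4-oxohex-5-enoate
Conditions: CuI (5 mol %), THF, −78 °C; aq NH4Cl
Reagents that add atoms: none
Why: Copper-catalysed acylation of a Grignard reagent; at −78 °C the acid chloride reacts much faster than the ester or the enone product, so the ketone should form without double or conjugate addition.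

Step 2
Reactants: 3 methyl 5-methyl-4-oxohex-5-enoate
Product: 4 methyl (4R)-4-hydroxy-5-methylhex-5-enoate
Conditions: (S)-1-methyl-3,3-diphenyltetrahydro-1H,3H-pyrrolo[1,2-c][1,3,2]oxazaborole (0.15 equiv), catecholborane (1.5 equiv), toluene, −78 °C; MeOH, pH 7 buffer
Reagents that add atoms: none
Why: Corey–Bakshi–Shibata reduction; the sp2-branched isopropenyl group acts as the large substituent, as aryl and alkenyl groups do, so the (S) catalyst should deliver hydride to the face that gives the (R) allylic alcohol, and the catalysed 1,2-reduction at −78 °C leaves alkene and ester untouched.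

Step 3
Reactants: 4 methyl (4R)-4-hydroxy-5-methylhex-5-enoate
Product: 5 methyl (4R)-5-methyl-4-(triethylsilyloxy)hex-5-enoate
Conditions: Et3SiCl, imidazole, CH2Cl2, 0 °C
Reagents that add atoms: chlorotriethylsilane, CC[Si](Cl)(CC)CC
Why: Standard silylation, run on crude 4 so that γ-lactonisation cannot compete; the triethylsilyl group is chosen because it can later be removed beside the TBS and TIPS ethers.

Step 4
Reactants: 5 methyl (4R)-5-methyl-4-(triethylsilyloxy)hex-5-enoate
Product: 6 (4R)-5-methyl-4-(triethylsilyloxy)hex-5-enoic acid
Conditions: LiOH·H2O, THF/MeOH/H2O, 0 °C; aq NaH2PO4 to pH 5, 0 °C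
Reagents that add atoms: lithium hydroxide, [Li+].[OH-]
Why: Ester saponification; the silyl ether tolerates cold aqueous hydroxide and buffered acidification, and the allylic stereocentre has no acidic hydrogen.

Step 5
Reactants: 7 benzyl alcohol
Product: 10 benzyloxyacetylene, via benzyl (E)-1,2-dichlorovinyl ether 8 (not isolated), via lithium benzyloxyacetylide 9 (not isolated)
Conditions: KH, THF, 0 °C; Cl2C=CHCl, −50 °C → rt; n-BuLi (2.5 equiv), −78 → −40 °C; MeOH, −78 °C; kept as a cold solution
Reagents that add atoms: trichloroethene, ClC=C(Cl)Cl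
Why: Ynol ether synthesis from trichloroethene: the alkoxide gives the dichlorovinyl ether, two equivalents of butyllithium effect elimination and chlorine–lithium exchange to the acetylide, and cold protonation gives the terminal ynol ether, which is not warmed because benzyl alkynyl ethers rearrange by a [3,3] shift near 60 °C.

Step 6
Reactants: 6 (4R)-5-methyl-4-(triethylsilyloxy)hex-5-enoic acid; 10 benzyloxyacetylene
Product: 13 3-(benzyloxy)-4-[(2R)-3-methyl-2-(triethylsilyloxy)but-3-en-1-yl]cyclobut-2-en-1-one (C4 epimers), via acid chloride 11 (not isolated), via alkylketene 12 (not isolated)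
Conditions: 1-chloro-N,N,2-trimethylprop-1-en-1-amine, CH2Cl2, 0 °C; then added slowly to 10 (2 equiv), Et3N, CH2Cl2, rt
Reagents that add atoms: none
Why: The chloroenamine makes the acid chloride under neutral conditions that spare the silyl ether; Et3N dehydrochlorinates it to the ketene, which undergoes the known [2+2] cycloaddition with an alkoxyacetylene, the ketene carbonyl carbon bonding to the unsubstituted alkyne carbon so that the alkoxy group ends on C3 and the side chain on C4.

Step 7
Reactants: 14 L-isoleucine
Product: 15 (2S,3S)-2-hydroxy-3-methylpentanoic acid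
Conditions: NaNO2, 1 M H2SO4, H2O, 0 °C → rt
Reagents that add atoms: water, O
Why: Diazotisation of an α-amino acid; neighbouring carboxylate participation gives two inversions and hence net retention at C2, and C3 is not involved.

Step 8
Reactants: 15 (2S,3S)-2-hydroxy-3-methylpentanoic acid
Product: 16 ethyl (2S,3S)-2-hydroxy-3-methylpentanoate
Conditions: EtOH, H2SO4 (cat.), reflux
Reagents that add atoms: ethanol, CCO
Why: Fischer esterification; neither stereocentre is affected by acid.

Step 9
Reactants: 16 ethyl (2S,3S)-2-hydroxy-3-methylpentanoate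
Product: 17 ethyl (2S,3S)-2-(tert-butyldimethylsilyloxy)-3-methylpentanoate
Conditions: t-BuMe2SiCl, imidazole, DMF, rt
Reagents that add atoms: tert-butylchlorodimethylsilane, CC(C)(C)[Si](C)(C)Cl
Why: Standard silylation; the TBS ether withstands the strongly basic homologation and the later thermolysis.

Step 10
Reactants: 17 ethyl (2S,3S)-2-(tert-butyldimethylsilyloxy)-3-methylpentanoate
Product: 19 triisopropyl{[(3S,4S)-3-(tert-butyldimethylsilyloxy)-4-methylhex-1-yn-1-yl]oxy}silane, via lithium ynolate 18 (not isolated)
Conditions: CH2Br2, lithium 2,2,6,6-tetramethylpiperidide, THF, −78 °C; 17; n-BuLi, −78 → 0 °C; i-Pr3SiCl, −78 °C → rt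
Reagents that add atoms: dibromomethane, BrCBr; chlorotriisopropylsilane, CC(C)[Si](Cl)(C(C)C)C(C)C
Why: Kowalski ester homologation stopped at the ynolate: dibromomethyllithium adds to the ester, bromine–lithium exchange on the dibromo enolate triggers 1,2-shift of the α-silyloxyalkyl group with retention, and the bulky silyl chloride silylates the ynolate on oxygen; the sec-butyl centre is not acidic.

Step 11
Reactants: 13 3-(benzyloxy)-4-[(2R)-3-methyl-2-(triethylsilyloxy)but-3-en-1-yl]cyclobut-2-en-1-one; 19 triisopropyl{[(3S,4S)-3-(tert-butyldimethylsilyloxy)-4-methylhex-1-yn-1-yl]oxy}silane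
Product: 24 3-(benzyloxy)-6-[(1S,2S)-1-(tert-butyldimethylsilyloxy)-2-methylbutyl]-2-[(2R)-3-methyl-2-(triethylsilyloxy)but-3-en-1-yl]-5-(triisopropylsilyloxy)phenol, via vinylketene 20 (not isolated), via cyclobutenone adduct 21 (not isolated), via dienylketene 22 (not isolated), via cyclohexadienone 23 (not isolated)
Conditions: 19 (1.5 equiv), toluene (0.4 M), argon, 80 °C then 110 °C
Reagents that add atoms: none
Why: Danheiser benzannulation, the strain-release benzannulation of a cyclobutenone with a heteroatom-substituted alkyne in its siloxyalkyne form. Heating opens 13 by 4π electrocyclic cleavage of the C1–C4 bond, the C4 alkyl group rotating outward, to vinylketene 20. The electron-rich siloxyalkyne then adds to the ketene in a [2+2] cycloaddition in which its oxygen-remote, nucleophilic carbon bonds to the ketene carbonyl carbon (C7–C7a) and its oxygen-bearing carbon to the ketene α-carbon (C5–C6), giving 21. A second, reversible 4π opening gives dienylketene 22, and ring A closes by thermal 6π electrocyclisation between the ketene carbon and the alkene terminus (C3a–C7a); tautomerisation of dienone 23 gives the phenol. The former cyclobutenone carbonyl therefore emerges as the only free hydroxyl, on C7a between the acyl-arm carbon and the side-chain carbon, while C4 carries the benzyl ether and C6 the silyl ether. No lasting stereocentre is created: the sp3 ring carbons of 21 and 23 vanish on aromatisation, and the three existing centres are insulated from the reacting π system. The only selectivity needed is the regiochemistry of the [2+2] step, which is fixed by the polarisation of the siloxyalkyne. The excess of 19 keeps 20 from acylating the product phenol.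

Step 12
Reactants: 24 3-(benzyloxy)-6-[(1S,2S)-1-(tert-butyldimethylsilyloxy)-2-methylbutyl]-2-[(2R)-3-methyl-2-(triethylsilyloxy)but-3-en-1-yl]-5-(triisopropylsilyloxy)phenol
Product: 25 3-(benzyloxy)-6-[(1S,2S)-1-(tert-butyldimethylsilyloxy)-2-methylbutyl]-2-[(2R)-2-hydroxy-3-methylbut-3-en-1-yl]-5-(triisopropylsilyloxy)phenol
Conditions: HF·pyridine, pyridine, THF, 0 °C
Reagents that add atoms: none
Why: Buffered HF·pyridine cleaves the unhindered secondary triethylsilyl ether much faster than the hindered benzylic TBS ether or the aryl TIPS ether, and the weakly acidic, non-solvolytic medium should not ionise the electron-rich benzylic silyl ether.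

Step 13
Reactants: 25 3-(benzyloxy)-6-[(1S,2S)-1-(tert-butyldimethylsilyloxy)-2-methylbutyl]-2-[(2R)-2-hydroxy-3-methylbut-3-en-1-yl]-5-(triisopropylsilyloxy)phenol
Product: 26 (2S)-4-(benzyloxy)-7-[(1S,2S)-1-(tert-butyldimethylsilyloxy)-2-methylbutyl]-2-(prop-1-en-2-yl)-6-(triisopropylsilyloxy)-2,3-dihydro-1-benzofuran
Conditions: PPh3, diisopropyl azodicarboxylate, THF (0.02 M), 0 °C → rt
Reagents that add atoms: none
Why: Intramolecular Mitsunobu etherification: the alkoxyphosphonium of the allylic alcohol is displaced by the C7a phenoxide in a 5-exo-tet SN2 closure with inversion, turning the (R) carbinol into (S)-C2; the C4 and C6 oxygens are blocked, and SN2′ attack would need a seven-membered ring.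

Step 14
Reactants: 26 (2S)-4-(benzyloxy)-7-[(1S,2S)-1-(tert-butyldimethylsilyloxy)-2-methylbutyl]-2-(prop-1-en-2-yl)-6-(triisopropylsilyloxy)-2,3-dihydro-1-benzofuran
Product: 27 (1S,2S)-1-[(2S)-4-(benzyloxy)-6-hydroxy-2-(prop-1-en-2-yl)-2,3-dihydro-1-benzofuran-7-yl]-2-methylbutan-1-ol
Conditions: Bu4NF (3 equiv), THF, 0 °C → rt; aq NH4Cl; used crude
Reagents that add atoms: none
Why: Fluoride removes the aryl TIPS ether at once and the hindered benzylic TBS ether more slowly; the medium stays basic and cold, so that the o-hydroxybenzylic alcohol should not lose water, and the product is oxidised without purification.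

Step 15
Reactants: 27 (1S,2S)-1-[(2S)-4-(benzyloxy)-6-hydroxy-2-(prop-1-en-2-yl)-2,3-dihydro-1-benzofuran-7-yl]-2-methylbutan-1-ol
Product: 28 (2S)-1-[(2S)-4-(benzyloxy)-6-hydroxy-2-(prop-1-en-2-yl)-2,3-dihydro-1-benzofuran-7-yl]-2-methylbutan-1-one
Conditions: MnO2 (activated, 20 equiv), CH2Cl2, rt
Reagents that add atoms: none
Why: Benzylic oxidation with MnO2, as used for o-hydroxybenzyl alcohols; the neutral heterogeneous oxidant leaves the phenol and the isopropenyl group alone, and the new ketone is held by a hydrogen bond to the C6 hydroxyl, which disfavours enolisation of the α-stereocentre.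

Step 16
Reactants: 28 (2S)-1-[(2S)-4-(benzyloxy)-6-hydroxy-2-(prop-1-en-2-yl)-2,3-dihydro-1-benzofuran-7-yl]-2-methylbutan-1-one
Product: 29 (2S)-1-[(2S)-4,6-dihydroxy-2-(prop-1-en-2-yl)-2,3-dihydro-1-benzofuran-7-yl]-2-methylbutan-1-one
Conditions: BCl3 (3 equiv), pentamethylbenzene (5 equiv), CH2Cl2, −78 °C; MeOH, then aq NaHCO3
Reagents that add atoms: none
Why: Lewis acid debenzylation with a non-basic cation scavenger: the C6 phenol and the ketone are tied up as a boron chelate, further BCl3 activates the benzyl ether, and pentamethylbenzene captures the benzyl cation at −78 °C before it or HCl can attack the isopropenyl group or the O1–C2 bond.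

Step 17
Reactants: 30 methyl 3-oxopentanoate; 31 N-methoxy-N-methylpropanamide
Product: 33 methyl 4-methyl-3,5-dioxoheptanoate, via dilithium dianion 32 (not isolated)
Conditions: LiN(i-Pr)2 (2.2 equiv), THF, −78 → 0 °C; 31, −78 → 0 °C; aq HCl
Reagents that add atoms: none
Why: γ-Acylation of a β-keto ester dianion: the dianion reacts at its more nucleophilic γ-carbon, and the stable tetrahedral adduct of the N-methoxy-N-methyl amide prevents over-addition and proton transfer from the product.

Step 18
Reactants: 33 methyl 4-methyl-3,5-dioxoheptanoate
Product: 34 6-ethyl-4-hydroxy-5-methyl-2H-pyran-2-one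
Conditions: 1,8-diazabicyclo[5.4.0]undec-7-ene (1.2 equiv), toluene, reflux; aq HCl
Reagents that add atoms: none
Why: Base-mediated lactonisation of a 3,5-dioxo ester: the C5 enolate oxygen attacks the ester, methanol is lost and the ring settles as the 4-hydroxypyran-2-one.

Step 19
Reactants: 34 6-ethyl-4-hydroxy-5-methyl-2H-pyran-2-one; 29 (2S)-1-[(2S)-4,6-dihydroxy-2-(prop-1-en-2-yl)-2,3-dihydro-1-benzofuran-7-yl]-2-methylbutan-1-one
Product: 37 3-({(2S)-4,6-dihydroxy-7-[(2S)-2-methylbutanoyl]-2-(prop-1-en-2-yl)-2,3-dihydro-1-benzofuran-5-yl}methyl)-6-ethyl-4-hydroxy-5-methyl-2H-pyran-2-one, via Mannich base 35 (not isolated), via methylidene dione 36 (not isolated)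
Conditions: 34 (1.5 equiv), N,N-dimethylmethyleneiminium iodide (1.5 equiv), MeCN, rt; then 29 (1.0 equiv), 60 °C
Reagents that add atoms: N,N-dimethylmethyleneiminium iodide, C=[N+](C)C.[I-]
Why: Mannich, retro-Mannich and Michael sequence of the kind used for methylene-bridged acylphloroglucinol–pyranone natural products: the pyranone is aminomethylated at C3′, the Mannich base loses dimethylamine on warming, and the methylidene dione is trapped by C5 of 29, the only free ring position and the most nucleophilic one; the stereocentres are not involved, and the weakly basic medium should leave the α-centre of the chelated ketone intact.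

## Compound list

1 | methyl 4-chloro-4-oxobutanoate | COC(=O)CCC(=O)Cl | starting material
2 | isopropenylmagnesium bromide | C=C(C)[Mg]Br | starting material
3 | methyl 5-methyl-4-oxohex-5-enoate | COC(=O)CCC(=O)C(C)=C | intermediate
4 | methyl (4R)-4-hydroxy-5-methylhex-5-enoate | COC(=O)CC[C@@H](O)C(C)=C | intermediate
5 | methyl (4R)-5-methyl-4-(triethylsilyloxy)hex-5-enoate | COC(=O)CC[C@@H](O[Si](CC)(CC)CC)C(C)=C | intermediate
6 | (4R)-5-methyl-4-(triethylsilyloxy)hex-5-enoic acid | OC(=O)CC[C@@H](O[Si](CC)(CC)CC)C(C)=C | intermediate
7 | benzyl alcohol | OCc1ccccc1 | starting material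
8 | benzyl (E)-1,2-dichlorovinyl ether | Cl/C=C(/Cl)OCc1ccccc1 | intermediate
9 | lithium benzyloxyacetylide | [Li]C#COCc1ccccc1 | intermediate
10 | benzyloxyacetylene | C#COCc1ccccc1 | intermediate
11 | (4R)-5-methyl-4-(triethylsilyloxy)hex-5-enoyl chloride | ClC(=O)CC[C@@H](O[Si](CC)(CC)CC)C(C)=C | intermediate
12 | (4R)-5-methyl-4-(triethylsilyloxy)hexa-1,5-dien-1-one (alkylketene) | O=C=CC[C@@H](O[Si](CC)(CC)CC)C(C)=C | intermediate
13 | 3-(benzyloxy)-4-[(2R)-3-methyl-2-(triethylsilyloxy)but-3-en-1-yl]cyclobut-2-en-1-one (C4 epimers) | O=C1C=C(OCc2ccccc2)C1C[C@@H](O[Si](CC)(CC)CC)C(C)=C | intermediate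
14 | L-isoleucine | N[C@@H]([C@@H](C)CC)C(=O)O | starting material
15 | (2S,3S)-2-hydroxy-3-methylpentanoic acid | O[C@@H]([C@@H](C)CC)C(=O)O | intermediate
16 | ethyl (2S,3S)-2-hydroxy-3-methylpentanoate | O[C@@H]([C@@H](C)CC)C(=O)OCC | intermediate
17 | ethyl (2S,3S)-2-(tert-butyldimethylsilyloxy)-3-methylpentanoate | CC(C)(C)[Si](C)(C)O[C@@H]([C@@H](C)CC)C(=O)OCC | intermediate
18 | lithium (3S,4S)-3-(tert-butyldimethylsilyloxy)-4-methylhex-1-yn-1-olate | CC(C)(C)[Si](C)(C)O[C@@H]([C@@H](C)CC)C#CO[Li] | intermediate
19 | triisopropyl{[(3S,4S)-3-(tert-butyldimethylsilyloxy)-4-methylhex-1-yn-1-yl]oxy}silane | CC(C)(C)[Si](C)(C)O[C@@H]([C@@H](C)CC)C#CO[Si](C(C)C)(C(C)C)C(C)C | intermediate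
20 | (3Z,6R)-3-(benzyloxy)-7-methyl-6-(triethylsilyloxy)octa-1,3,7-trien-1-one (vinylketene) | O=C=C/C(OCc1ccccc1)=C/C[C@@H](O[Si](CC)(CC)CC)C(C)=C | intermediate
21 | 4-[(1Z,4R)-1-(benzyloxy)-5-methyl-4-(triethylsilyloxy)hexa-1,5-dien-1-yl]-2-[(1S,2S)-1-(tert-butyldimethylsilyloxy)-2-methylbutyl]-3-(triisopropylsilyloxy)cyclobut-2-en-1-one (C4 epimers) | O=C1C([C@@H](O[Si](C)(C)C(C)(C)C)[C@@H](C)CC)=C(O[Si](C(C)C)(C(C)C)C(C)C)C1/C(OCc2ccccc2)=C/C[C@@H](O[Si](CC)(CC)CC)C(C)=C | intermediate
22 | (3E,5Z,8R)-5-(benzyloxy)-2-[(1S,2S)-1-(tert-butyldimethylsilyloxy)-2-methylbutyl]-9-methyl-8-(triethylsilyloxy)-3-(triisopropylsilyloxy)deca-1,3,5,9-tetraen-1-one (dienylketene) | O=C=C([C@@H](O[Si](C)(C)C(C)(C)C)[C@@H](C)CC)/C(O[Si](C(C)C)(C(C)C)C(C)C)=C\C(OCc1ccccc1)=C\C[C@@H](O[Si](CC)(CC)CC)C(C)=C | intermediate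
23 | 5-(benzyloxy)-2-[(1S,2S)-1-(tert-butyldimethylsilyloxy)-2-methylbutyl]-6-[(2R)-3-methyl-2-(triethylsilyloxy)but-3-en-1-yl]-3-(triisopropylsilyloxy)cyclohexa-2,4-dien-1-one (C6 epimers) | O=C1C([C@@H](O[Si](C)(C)C(C)(C)C)[C@@H](C)CC)=C(O[Si](C(C)C)(C(C)C)C(C)C)C=C(OCc2ccccc2)C1C[C@@H](O[Si](CC)(CC)CC)C(C)=C | intermediate
24 | 3-(benzyloxy)-6-[(1S,2S)-1-(tert-butyldimethylsilyloxy)-2-methylbutyl]-2-[(2R)-3-methyl-2-(triethylsilyloxy)but-3-en-1-yl]-5-(triisopropylsilyloxy)phenol | CC(C)(C)[Si](C)(C)O[C@@H]([C@@H](C)CC)c1c(O)c(C[C@@H](O[Si](CC)(CC)CC)C(C)=C)c(OCc2ccccc2)cc1O[Si](C(C)C)(C(C)C)C(C)C | intermediate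
25 | 3-(benzyloxy)-6-[(1S,2S)-1-(tert-butyldimethylsilyloxy)-2-methylbutyl]-2-[(2R)-2-hydroxy-3-methylbut-3-en-1-yl]-5-(triisopropylsilyloxy)phenol | CC(C)(C)[Si](C)(C)O[C@@H]([C@@H](C)CC)c1c(O)c(C[C@@H](O)C(C)=C)c(OCc2ccccc2)cc1O[Si](C(C)C)(C(C)C)C(C)C | intermediate
26 | (2S)-4-(benzyloxy)-7-[(1S,2S)-1-(tert-butyldimethylsilyloxy)-2-methylbutyl]-2-(prop-1-en-2-yl)-6-(triisopropylsilyloxy)-2,3-dihydro-1-benzofuran | C=C(C)[C@@H]1Cc2c(OCc3ccccc3)cc(O[Si](C(C)C)(C(C)C)C(C)C)c([C@@H](O[Si](C)(C)C(C)(C)C)[C@@H](C)CC)c2O1 | intermediate
27 | (1S,2S)-1-[(2S)-4-(benzyloxy)-6-hydroxy-2-(prop-1-en-2-yl)-2,3-dihydro-1-benzofuran-7-yl]-2-methylbutan-1-ol | C=C(C)[C@@H]1Cc2c(OCc3ccccc3)cc(O)c([C@@H](O)[C@@H](C)CC)c2O1 | intermediate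
28 | (2S)-1-[(2S)-4-(benzyloxy)-6-hydroxy-2-(prop-1-en-2-yl)-2,3-dihydro-1-benzofuran-7-yl]-2-methylbutan-1-one | C=C(C)[C@@H]1Cc2c(OCc3ccccc3)cc(O)c(C(=O)[C@@H](C)CC)c2O1 | intermediate
29 | (2S)-1-[(2S)-4,6-dihydroxy-2-(prop-1-en-2-yl)-2,3-dihydro-1-benzofuran-7-yl]-2-methylbutan-1-one | C=C(C)[C@@H]1Cc2c(O)cc(O)c(C(=O)[C@@H](C)CC)c2O1 | intermediate
30 | methyl 3-oxopentanoate | CCC(=O)CC(=O)OC | starting material
31 | N-methoxy-N-methylpropanamide | CCC(=O)N(C)OC | starting material
32 | dilithium dianion of methyl 3-oxopentanoate | CC=C(O[Li])C=C(O[Li])OC | intermediate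
33 | methyl 4-methyl-3,5-dioxoheptanoate (racemic at C4) | CCC(=O)C(C)C(=O)CC(=O)OC | intermediate
34 | 6-ethyl-4-hydroxy-5-methyl-2H-pyran-2-one | CCc1oc(=O)cc(O)c1C | intermediate
35 | 3-[(dimethylamino)methyl]-6-ethyl-4-hydroxy-5-methyl-2H-pyran-2-one | CCc1oc(=O)c(CN(C)C)c(O)c1C | intermediate
36 | 6-ethyl-5-methyl-3-methylidene-2H-pyran-2,4(3H)-dione | CCC1=C(C)C(=O)C(=C)C(=O)O1 | intermediate
37 | 3-({(2S)-4,6-dihydroxy-7-[(2S)-2-methylbutanoyl]-2-(prop-1-en-2-yl)-2,3-dihydro-1-benzofuran-5-yl}methyl)-6-ethyl-4-hydroxy-5-methyl-2H-pyran-2-one | C=C(C)[C@@H]1Cc2c(O)c(Cc3c(O)c(C)c(CC)oc3=O)c(O)c(C(=O)[C@@H](C)CC)c2O1 | target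

## Step count and least certain steps

Total step count: 19. Longest linear sequence: 12 steps (steps 1 to 4, 6, 11 to 16 and 19).

**Step 11 (key step).**
- What may go wrong: the donor-substituted cyclobutenone may open only at a temperature at which the vinylketene is lost to dimerisation or to O-acylation of the product phenol. Cycloaddition at the branched, silyloxy-bearing alkyne terminus may be slow, and the cascade may stall at the cyclobutenone adduct.
- Fallback: it sets out from 13 and 19 and comes back at 24. The ketenes are generated with light instead of heat, and the cascade is divided into two operations. Irradiation of 13 with excess 19 through Pyrex at room temperature opens the cyclobutenone photochemically, so that the [2+2] step runs cold. The adduct 21 is then isolated and converted into 24 by further irradiation or by brief warming in a separate flask. No further compound is needed (F0).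

**Step 6.**
- What may go wrong: the benzyl ynol ether may be lost to its sigmatropic shift or on handling, and slow trapping then lets the aldoketene dimerise.
- Fallback: it sets out from 6 and comes back at 13. The ketene is generated in the same way but trapped with commercial ethoxyacetylene, which is thermally robust and can be used in large excess, to give 3-ethoxy-4-[(2R)-3-methyl-2-(triethylsilyloxy)but-3-en-1-yl]cyclobut-2-en-1-one F1. The ethoxy group is then exchanged for benzyloxy by mild acid-catalysed vinylogous transesterification with benzyl alcohol 7 over molecular sieves, kept cold so that the double bond does not migrate toward the substituted ring carbon.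

**Step 14 (with step 15).**
- What may go wrong: the free o-hydroxybenzylic alcohol may lose water to a quinone methide, whose 1,5-hydrogen shift would erase the α-stereocentre, and oxidation of the hindered carbinol beside a free phenol may be slow.
- Fallback: it sets out from 26 and comes back at 28. The benzylic silyl ether is oxidised directly with 2,3-dichloro-5,6-dicyano-1,4-benzoquinone in buffered wet CH2Cl2 (hydride abstraction at the trioxygenated benzylic position, then loss of the silyl group). This gives (2S)-1-[(2S)-4-(benzyloxy)-2-(prop-1-en-2-yl)-6-(triisopropylsilyloxy)-2,3-dihydro-1-benzofuran-7-yl]-2-methylbutan-1-one F2, so that no free benzylic alcohol is ever formed. Cold acetic acid-buffered Bu4NF then removes the aryl silyl group.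

**Step 16.**
- What may go wrong: the Lewis acid may open the allylic O1–C2 bond with chelation help from the ketone, or HCl may add to the isopropenyl group.
- Fallback: it sets out from 28 and comes back at 29. The Lewis acid is avoided altogether by silane transfer hydrogenolysis (Et3SiH, Pd(OAc)2 as catalyst, Et3N, CH2Cl2, rt), a method known to cleave aryl benzyl ethers while sparing alkenes. It gives toluene and the aryl silyl ether (2S)-1-[(2S)-6-hydroxy-2-(prop-1-en-2-yl)-4-(triethylsilyloxy)-2,3-dihydro-1-benzofuran-7-yl]-2-methylbutan-1-one F3, which is desilylated with buffered Bu4NF at 0 °C.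

**Step 19.**
- What may go wrong: the methylidene dione may be captured by unreacted pyranone, or the one-carbon unit may exchange between partners, so that symmetric dimers form at the expense of the crossed product.
- Fallback: it sets out from 29 and comes back at 37. The bridge carbon is first fixed on C5 by Vilsmeier–Haack formylation (POCl3, DMF, EtOAc, 0 °C; aqueous NaOAc) to give (2S)-4,6-dihydroxy-7-[(2S)-2-methylbutanoyl]-2-(prop-1-en-2-yl)-2,3-dihydro-1-benzofuran-5-carbaldehyde F4. The aldehyde is then joined to 34 by organocatalytic reductive alkylation (L-proline as catalyst, diethyl 2,6-dimethyl-1,4-dihydropyridine-3,5-dicarboxylate as hydride donor, CH2Cl2, rt): Knoevenagel condensation followed by conjugate reduction, which can only give the crossed product.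

## Further compounds

F0 | step 11 | none | none
F1 | step 6 | 3-ethoxy-4-[(2R)-3-methyl-2-(triethylsilyloxy)but-3-en-1-yl]cyclobut-2-en-1-one (C4 epimers) | O=C1C=C(OCC)C1C[C@@H](O[Si](CC)(CC)CC)C(C)=C
F2 | step 14 | (2S)-1-[(2S)-4-(benzyloxy)-2-(prop-1-en-2-yl)-6-(triisopropylsilyloxy)-2,3-dihydro-1-benzofuran-7-yl]-2-methylbutan-1-one | C=C(C)[C@@H]1Cc2c(OCc3ccccc3)cc(O[Si](C(C)C)(C(C)C)C(C)C)c(C(=O)[C@@H](C)CC)c2O1
F3 | step 16 | (2S)-1-[(2S)-6-hydroxy-2-(prop-1-en-2-yl)-4-(triethylsilyloxy)-2,3-dihydro-1-benzofuran-7-yl]-2-methylbutan-1-one | C=C(C)[C@@H]1Cc2c(O[Si](CC)(CC)CC)cc(O)c(C(=O)[C@@H](C)CC)c2O1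
F4 | step 19 | (2S)-4,6-dihydroxy-7-[(2S)-2-methylbutanoyl]-2-(prop-1-en-2-yl)-2,3-dihydro-1-benzofuran-5-carbaldehyde | C=C(C)[C@@H]1Cc2c(O)c(C=O)c(O)c(C(=O)[C@@H](C)CC)c2O1
A1 | alternative 1 | (2S)-1-[(2S)-4,6-bis(methoxymethoxy)-2-(prop-1-en-2-yl)-2,3-dihydro-1-benzofuran-7-yl]-2-methylbutan-1-one | C=C(C)[C@@H]1Cc2c(OCOC)cc(OCOC)c(C(=O)[C@@H](C)CC)c2O1
A2 | alternative 1 | (2S)-1-[3-bromo-2-hydroxy-4,6-bis(methoxymethoxy)phenyl]-2-methylbutan-1-one | Brc1c(O)c(C(=O)[C@@H](C)CC)c(OCOC)cc1OCOC
A3 | alternative 1 | isoprene (2-methylbuta-1,3-diene) | C=CC(C)=C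
A4 | alternative 2 | (2S)-1-{3-[(2R)-2-(tert-butyldimethylsilyloxy)-3-methylbut-3-en-1-yl]-2-hydroxy-4,6-bis(methoxymethoxy)phenyl}-2-methylbutan-1-one | C=C(C)[C@H](O[Si](C)(C)C(C)(C)C)Cc1c(O)c(C(=O)[C@@H](C)CC)c(OCOC)cc1OCOC
A5 | alternative 2 | 2-[(2R)-2-(tert-butyldimethylsilyloxy)-3-methylbut-3-en-1-yl]-3,5-bis(methoxymethoxy)-6-(trimethylsilyl)phenyl trifluoromethanesulfonate | C=C(C)[C@H](O[Si](C)(C)C(C)(C)C)Cc1c(OS(=O)(=O)C(F)(F)F)c([Si](C)(C)C)c(OCOC)cc1OCOC
A6 | alternative 2 | caesium (2S)-2-methylbutanoate | [Cs+].[O-]C(=O)[C@@H](C)CC
A7 | alternative 3 | 3-({(2S)-4,6-bis(tert-butyldimethylsilyloxy)-7-[(2S)-2-methylbutanoyl]-2-(prop-1-en-2-yl)-2,3-dihydro-1-benzofuran-5-yl}methyl)-6-ethyl-4-hydroxy-5-methyl-2H-pyran-2-one | C=C(C)[C@@H]1Cc2c(O[Si](C)(C)C(C)(C)C)c(Cc3c(O)c(C)c(CC)oc3=O)c(O[Si](C)(C)C(C)(C)C)c(C(=O)[C@@H](C)CC)c2O1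
A8 | alternative 3 | 2-({(2S)-4,6-bis(tert-butyldimethylsilyloxy)-7-[(2S)-2-methylbutanoyl]-2-(prop-1-en-2-yl)-2,3-dihydro-1-benzofuran-5-yl}methyl)propanedioyl dichloride | C=C(C)[C@@H]1Cc2c(O[Si](C)(C)C(C)(C)C)c(CC(C(=O)Cl)C(=O)Cl)c(O[Si](C)(C)C(C)(C)C)c(C(=O)[C@@H](C)CC)c2O1
A9 | alternative 3 | trimethyl(pent-2-en-3-yloxy)silane (mixture of geometric isomers) | CC=C(CC)O[Si](C)(C)C
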